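**Retrosynthetic overview**
1. Numbering: ring C1 (bears CO2Me) to C14, stereocentre C4; side chain C15(Me)=C16–C17–C18=C19Me2.
2. The only ring (14-membered) is formed last, at C1=C2, by intramolecular Horner–Wadsworth–Emmons olefination of an aldehyde/α-phosphono ester.
3. C3–C4, the C4 stereocentre and the (E)-C15=C16 olefin come from a Johnson–Claisen rearrangement of an (R)-C16 allylic alcohol (1,3-chirality transfer); the phosphonoacetate is attached by alkylation at C14.
4. Key bond C16–C17: intermolecular asymmetric carbonyl allylation (Brown allylboration) joining the enal fragment with the allyl fragment; cross-metathesis then completes the prenyl end.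
5. The enal fragment (C4–C16, both ring (E)-olefins in place) comes from (2E,6E)-farnesol by one-carbon head homologation and SeO2 oxidation of the terminal (E)-methyl.

Assumption: commercial (2E,6E)-farnesol of at least 96% isomeric purity is the starting material.

**Route**

Step 1
Reactants: 1 (2E,6E)-farnesol
Product: 2 (2E,6E)-farnesal
Conditions: activated MnO2 (15 equiv), CH2Cl2, rt
Reagents that add atoms: none
Why: MnO2 allylic oxidation is selective for the allylic alcohol and keeps the (E)-geometry of the enal.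

Step 2
Reactants: 2 (2E,6E)-farnesal; 3 methyltriphenylphosphonium bromide
Product: 5 (3E,7E)-4,8,12-trimethyltrideca-1,3,7,11-tetraene, via methylenetriphenylphosphorane 4 (not isolated)
Conditions: 3, n-BuLi, THF, 0 °C; then 2, 0 °C → rt
Reagents that add atoms: none
Why: Wittig methylenation of the enal is fast and does not touch the trisubstituted (E)-olefins.

Step 3
Reactants: 5 (3E,7E)-4,8,12-trimethyltrideca-1,3,7,11-tetraene
Product: 7 (3E,7E)-4,8,12-trimethyltrideca-3,7,11-trien-1-ol, via B-alkyl-9-BBN adduct 6 (not isolated)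
Conditions: 9-BBN (1.1 equiv), THF, 0 °C → rt; then 3 M NaOH, 30% H2O2, 0 °C → rt
Reagents that add atoms: hydrogen peroxide, OO
Why: Brown hydroboration–oxidation with the bulky 9-BBN attacks only the monosubstituted terminal olefin, anti-Markovnikov, and gives the homoallylic alcohol.

Step 4
Reactants: 7 (3E,7E)-4,8,12-trimethyltrideca-3,7,11-trien-1-ol
Product: 8 (6E,10E)-13-chloro-2,6,10-trimethyltrideca-2,6,10-triene
Conditions: PPh3, N-chlorosuccinimide, THF, 0 °C → rt
Reagents that add atoms: N-chlorosuccinimide, O=C1CCC(=O)N1Cl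
Why: Appel-type SN2 chlorination of the primary alcohol gives a robust handle for the later alkylation without allylic transposition.

Step 5
Reactants: 8 (6E,10E)-13-chloro-2,6,10-trimethyltrideca-2,6,10-triene
Product: 9 (2E,6E,10E)-13-chloro-2,6,10-trimethyltrideca-2,6,10-trien-1-ol
Conditions: SeO2 (0.2 equiv), t-BuOOH (3 equiv), salicylic acid (0.1 equiv), CH2Cl2, 0 °C → rt; stop at about 60% conversion and recycle 8
Reagents that add atoms: tert-butyl hydroperoxide, CC(C)(C)OO
Why: Sharpless catalytic SeO2 allylic oxidation (ene reaction then [2,3]-shift) hydroxylates the (E)-methyl of the terminal isopropylidene, the least hindered trisubstituted olefin.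

Step 6
Reactants: 9 (2E,6E,10E)-13-chloro-2,6,10-trimethyltrideca-2,6,10-trien-1-ol
Product: 10 (2E,6E,10E)-13-chloro-2,6,10-trimethyltrideca-2,6,10-trienal
Conditions: activated MnO2 (15 equiv), CH2Cl2, rt
Reagents that add atoms: none
Why: MnO2 allylic oxidation gives the (E)-enal and also converges any enal already formed in step 5.

Step 7
Reactants: 10 (2E,6E,10E)-13-chloro-2,6,10-trimethyltrideca-2,6,10-trienal; 11 allylmagnesium bromide
Product: 14 (4R,5E,9E,13E)-16-chloro-5,9,13-trimethylhexadeca-1,5,9,13-tetraen-4-ol, via (+)-B-allyldiisopinocampheylborane 12 (not isolated), via diisopinocampheylborinate ester 13 (not isolated)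
Conditions: (+)-Ipc2BOMe [from (−)-α-pinene], 11, Et2O, 0 °C → rt; then 10, −78 °C; then 3 M NaOH, 30% H2O2, rt
Reagents that add atoms: none
Why: Brown asymmetric allylboration (carbonyl allylation through a chair Zimmerman–Traxler transition state) delivers the allyl group to the Re face of the enal and sets the (R)-carbinol centre in about 92–96% ee.

Step 8
Reactants: 14 (4R,5E,9E,13E)-16-chloro-5,9,13-trimethylhexadeca-1,5,9,13-tetraen-4-ol; 15 2-methylbut-2-ene
Product: 16 (5R,6E,10E,14E)-17-chloro-2,6,10,14-tetramethylheptadeca-2,6,10,14-tetraen-5-ol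
Conditions: 15 (co-solvent, large excess), second-generation Grubbs catalyst RuCl2(=CHPh)(PCy3)(SIMes) (3 mol %), CH2Cl2, 35 °C, sealed
Reagents that add atoms: none
Why: Olefin cross-metathesis turns the only monosubstituted olefin into the prenyl terminus while the hindered trisubstituted olefins and the carbinol centre stay untouched.

Step 9
Reactants: 16 (5R,6E,10E,14E)-17-chloro-2,6,10,14-tetramethylheptadeca-2,6,10,14-tetraen-5-ol; 17 trimethyl orthoacetate
Product: 19 methyl (3R,4E)-3-[(3E,7E)-10-chloro-3,7-dimethyldeca-3,7-dien-1-yl]-4,8-dimethylnona-4,7-dienoate, via mixed ketene acetal 18 (not isolated)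
Conditions: 17 (8 equiv), EtCO2H (0.1 equiv), xylene, 135 °C, MeOH distilled off
Reagents that add atoms: none
Why: The Johnson–Claisen rearrangement runs through a chair transition state with the prenyl-CH2 group equatorial, so the (R)-carbinol and the (E)-olefin give the (R)-C4 centre and the (E)-C15=C16 olefin by suprafacial 1,3-chirality transfer.

Step 10
Reactants: 19 methyl (3R,4E)-3-[(3E,7E)-10-chloro-3,7-dimethyldeca-3,7-dien-1-yl]-4,8-dimethylnona-4,7-dienoate
Product: 20 (3R,4E)-3-[(3E,7E)-10-chloro-3,7-dimethyldeca-3,7-dien-1-yl]-4,8-dimethylnona-4,7-dien-1-ol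
Conditions: i-Bu2AlH (2.5 equiv), CH2Cl2, −78 → 0 °C; aqueous KNaC4H4O6 work-up
Reagents that add atoms: none
Why: Hydride reduction of the ester to the primary alcohol leaves the alkyl chloride, the olefins and the C4 centre unchanged.

Step 11
Reactants: 20 (3R,4E)-3-[(3E,7E)-10-chloro-3,7-dimethyldeca-3,7-dien-1-yl]-4,8-dimethylnona-4,7-dien-1-ol
Product: 21 tert-butyl{[(3R,4E)-3-[(3E,7E)-10-chloro-3,7-dimethyldeca-3,7-dien-1-yl]-4,8-dimethylnona-4,7-dien-1-yl]oxy}dimethylsilane
Conditions: t-BuMe2SiCl, imidazole, CH2Cl2, rt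
Reagents that add atoms: tert-butyldimethylsilyl chloride, CC(C)(C)[Si](C)(C)Cl
Why: Silylation masks the future aldehyde carbon (C2) during the base-mediated alkylation.

Step 12
Reactants: 21 tert-butyl{[(3R,4E)-3-[(3E,7E)-10-chloro-3,7-dimethyldeca-3,7-dien-1-yl]-4,8-dimethylnona-4,7-dien-1-yl]oxy}dimethylsilane; 22 methyl 2-(diethoxyphosphoryl)acetate
Product: 25 methyl (5E,9E,13R,14E)-13-(2-{[tert-butyl(dimethyl)silyl]oxy}ethyl)-2-(diethoxyphosphoryl)-6,10,14,18-tetramethylnonadeca-5,9,14,17-tetraenoate (C2 epimers), via sodium phosphonoacetate 23 (not isolated), via primary iodide 24 (not isolated)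
Conditions: 22 (2.5 equiv), NaH (2.3 equiv), DMF, 0 °C → rt; then 21, NaI (1 equiv), 65 °C
Reagents that add atoms: none
Why: In-situ Finkelstein exchange gives the primary iodide, which the soft phosphonoacetate anion displaces in an SN2 C-alkylation; the new α-centre is an epimer mixture that is erased in step 15.

Step 13
Reactants: 25 methyl (5E,9E,13R,14E)-13-(2-{[tert-butyl(dimethyl)silyl]oxy}ethyl)-2-(diethoxyphosphoryl)-6,10,14,18-tetramethylnonadeca-5,9,14,17-tetraenoate
Product: 26 methyl (5E,9E,13R,14E)-2-(diethoxyphosphoryl)-13-(2-hydroxyethyl)-6,10,14,18-tetramethylnonadeca-5,9,14,17-tetraenoate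
Conditions: camphorsulfonic acid (0.1 equiv), MeOH/CH2Cl2, 0 °C → rt
Reagents that add atoms: none
Why: Acid-catalysed methanolysis removes the primary silyl ether without touching the methyl ester, the phosphonate or the olefins.

Step 14
Reactants: 26 methyl (5E,9E,13R,14E)-2-(diethoxyphosphoryl)-13-(2-hydroxyethyl)-6,10,14,18-tetramethylnonadeca-5,9,14,17-tetraenoate
Product: 27 methyl (5E,9E,13R,14E)-2-(diethoxyphosphoryl)-6,10,14,18-tetramethyl-13-(2-oxoethyl)nonadeca-5,9,14,17-tetraenoate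
Conditions: Dess–Martin periodinane (1.3 equiv), CH2Cl2, 0 °C → rt; used at once
Reagents that add atoms: none
Why: Dess–Martin oxidation gives the aldehyde under neutral conditions, so no premature olefination occurs and C4 (β to the carbonyl) cannot epimerise.

Step 15
Reactants: 27 methyl (5E,9E,13R,14E)-2-(diethoxyphosphoryl)-6,10,14,18-tetramethyl-13-(2-oxoethyl)nonadeca-5,9,14,17-tetraenoate
Product: 28 methyl (1E,4R,7E,11E)-7,11-dimethyl-4-[(2E)-6-methylhepta-2,5-dien-2-yl]cyclotetradeca-1,7,11-triene-1-carboxylate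
Conditions: LiCl (10 equiv), DBU (5 equiv), MeCN, rt; syringe-pump addition of 27 over 12 h, final 1 mM
Reagents that add atoms: none
Why: Intramolecular Horner–Wadsworth–Emmons olefination under Masamune–Roush conditions at high dilution closes the 14-membered ring and gives the favoured (E)-enoate (CO2Me trans to C3).

**Compound list**
1 | (2E,6E)-3,7,11-trimethyldodeca-2,6,10-trien-1-ol, (E,E)-farnesol | CC(C)=CCC/C(C)=C/CC/C(C)=C/CO | starting material
2 | (2E,6E)-3,7,11-trimethyldodeca-2,6,10-trienal, (E,E)-farnesal | CC(C)=CCC/C(C)=C/CC/C(C)=C/C=O | intermediate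
3 | methyltriphenylphosphonium bromide | C[P+](c1ccccc1)(c1ccccc1)c1ccccc1.[Br-] | starting material
4 | methylenetriphenylphosphorane | C=P(c1ccccc1)(c1ccccc1)c1ccccc1 | intermediate
5 | (3E,7E)-4,8,12-trimethyltrideca-1,3,7,11-tetraene | CC(C)=CCC/C(C)=C/CC/C(C)=C/C=C | intermediate
6 | 9-[(3E,7E)-4,8,12-trimethyltrideca-3,7,11-trien-1-yl]-9-borabicyclo[3.3.1]nonane | CC(C)=CCC/C(C)=C/CC/C(C)=C/CCB1C2CCCC1CCC2 | intermediate
7 | (3E,7E)-4,8,12-trimethyltrideca-3,7,11-trien-1-ol, (E,E)-homofarnesol | CC(C)=CCC/C(C)=C/CC/C(C)=C/CCO | intermediate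
8 | (6E,10E)-13-chloro-2,6,10-trimethyltrideca-2,6,10-triene | CC(C)=CCC/C(C)=C/CC/C(C)=C/CCCl | intermediate
9 | (2E,6E,10E)-13-chloro-2,6,10-trimethyltrideca-2,6,10-trien-1-ol | OC/C(C)=C/CC/C(C)=C/CC/C(C)=C/CCCl | intermediate
10 | (2E,6E,10E)-13-chloro-2,6,10-trimethyltrideca-2,6,10-trienal | O=C/C(C)=C/CC/C(C)=C/CC/C(C)=C/CCCl | intermediate
11 | allylmagnesium bromide | C=CC[Mg]Br | starting material
12 | (+)-B-allyldiisopinocampheylborane, Ipc groups from (−)-α-pinene | C=CCB([C@H]1C[C@H]2C[C@@H]([C@@H]1C)C2(C)C)[C@H]1C[C@H]2C[C@@H]([C@@H]1C)C2(C)C | intermediate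
13 | (4R,5E,9E,13E)-16-chloro-5,9,13-trimethylhexadeca-1,5,9,13-tetraen-4-yl diisopinocampheylborinate | C=CC[C@@H](OB([C@H]1C[C@H]2C[C@@H]([C@@H]1C)C2(C)C)[C@H]1C[C@H]2C[C@@H]([C@@H]1C)C2(C)C)/C(C)=C/CC/C(C)=C/CC/C(C)=C/CCCl | intermediate
14 | (4R,5E,9E,13E)-16-chloro-5,9,13-trimethylhexadeca-1,5,9,13-tetraen-4-ol | C=CC[C@@H](O)/C(C)=C/CC/C(C)=C/CC/C(C)=C/CCCl | intermediate
15 | 2-methylbut-2-ene | CC=C(C)C | starting material
16 | (5R,6E,10E,14E)-17-chloro-2,6,10,14-tetramethylheptadeca-2,6,10,14-tetraen-5-ol | CC(C)=CC[C@@H](O)/C(C)=C/CC/C(C)=C/CC/C(C)=C/CCCl | intermediate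
17 | trimethyl orthoacetate (1,1,1-trimethoxyethane) | CC(OC)(OC)OC | starting material
18 | (5R,6E,10E,14E)-17-chloro-5-[(1-methoxyethenyl)oxy]-2,6,10,14-tetramethylheptadeca-2,6,10,14-tetraene | C=C(OC)O[C@H](CC=C(C)C)/C(C)=C/CC/C(C)=C/CC/C(C)=C/CCCl | intermediate
19 | methyl (3R,4E)-3-[(3E,7E)-10-chloro-3,7-dimethyldeca-3,7-dien-1-yl]-4,8-dimethylnona-4,7-dienoate | COC(=O)C[C@H](/C(C)=C/CC=C(C)C)CC/C(C)=C/CC/C(C)=C/CCCl | intermediate
20 | (3R,4E)-3-[(3E,7E)-10-chloro-3,7-dimethyldeca-3,7-dien-1-yl]-4,8-dimethylnona-4,7-dien-1-ol | OCC[C@H](/C(C)=C/CC=C(C)C)CC/C(C)=C/CC/C(C)=C/CCCl | intermediate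
21 | tert-butyl{[(3R,4E)-3-[(3E,7E)-10-chloro-3,7-dimethyldeca-3,7-dien-1-yl]-4,8-dimethylnona-4,7-dien-1-yl]oxy}dimethylsilane | CC(C)(C)[Si](C)(C)OCC[C@H](/C(C)=C/CC=C(C)C)CC/C(C)=C/CC/C(C)=C/CCCl | intermediate
22 | methyl 2-(diethoxyphosphoryl)acetate | CCOP(=O)(OCC)CC(=O)OC | starting material
23 | sodium salt of methyl 2-(diethoxyphosphoryl)acetate | [Na+].CCOP(=O)(OCC)[CH-]C(=O)OC | intermediate
24 | tert-butyl{[(3R,4E)-3-[(3E,7E)-10-iodo-3,7-dimethyldeca-3,7-dien-1-yl]-4,8-dimethylnona-4,7-dien-1-yl]oxy}dimethylsilane | CC(C)(C)[Si](C)(C)OCC[C@H](/C(C)=C/CC=C(C)C)CC/C(C)=C/CC/C(C)=C/CCI | intermediate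
25 | methyl (5E,9E,13R,14E)-13-(2-{[tert-butyl(dimethyl)silyl]oxy}ethyl)-2-(diethoxyphosphoryl)-6,10,14,18-tetramethylnonadeca-5,9,14,17-tetraenoate (C2 epimers) | CC(C)(C)[Si](C)(C)OCC[C@H](/C(C)=C/CC=C(C)C)CC/C(C)=C/CC/C(C)=C/CCC(C(=O)OC)P(=O)(OCC)OCC | intermediate
26 | methyl (5E,9E,13R,14E)-2-(diethoxyphosphoryl)-13-(2-hydroxyethyl)-6,10,14,18-tetramethylnonadeca-5,9,14,17-tetraenoate (C2 epimers) | OCC[C@H](/C(C)=C/CC=C(C)C)CC/C(C)=C/CC/C(C)=C/CCC(C(=O)OC)P(=O)(OCC)OCC | intermediate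
27 | methyl (5E,9E,13R,14E)-2-(diethoxyphosphoryl)-6,10,14,18-tetramethyl-13-(2-oxoethyl)nonadeca-5,9,14,17-tetraenoate (C2 epimers) | O=CC[C@H](/C(C)=C/CC=C(C)C)CC/C(C)=C/CC/C(C)=C/CCC(C(=O)OC)P(=O)(OCC)OCC | intermediate
28 | methyl (1E,4R,7E,11E)-7,11-dimethyl-4-[(2E)-6-methylhepta-2,5-dien-2-yl]cyclotetradeca-1,7,11-triene-1-carboxylate | COC(=O)/C1=C/C[C@H](/C(C)=C/CC=C(C)C)CC/C(C)=C/CC/C(C)=C/CC1 | target

**Step count**
Total: 15 steps. Longest linear sequence: 15 steps, from (E,E)-farnesol 1.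

**Steps most likely to fail**

Step 5 (allylic oxidation: three trisubstituted olefins compete and the yield is usually only moderate). The fallback sets out from 8 and comes back at 10; it degrades and rebuilds the chain end instead of oxidising it in place. N-Bromosuccinimide in THF/H2O at 0 °C attacks the terminal isopropylidene selectively and gives (6E,10E)-3-bromo-13-chloro-2,6,10-trimethyltrideca-6,10-dien-2-ol F1. K2CO3 in MeOH closes it to 3-[(3E,7E)-10-chloro-3,7-dimethyldeca-3,7-dien-1-yl]-2,2-dimethyloxirane F2. HIO4 in wet THF cleaves the epoxide to (4E,8E)-11-chloro-4,8-dimethylundeca-4,8-dienal F3. A Wittig reaction of that aldehyde with 2-(triphenylphosphoranylidene)propanal in toluene at 110 °C gives enal 10 directly with high (E)-selectivity, so step 6 is not needed.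

Step 8 (cross-metathesis in a polyene: incomplete conversion or attack on internal olefins is possible). The fallback sets out from 10 and comes back at 16; the prenyl group is brought in complete by an α-selective carbonyl prenylation and the stereocentre is set afterwards by reduction. Prenylbarium chloride, (CH3)2C=CHCH2BaCl, is made from prenyl chloride and barium metal obtained by reducing BaI2 with LiC12H10 in THF at −78 °C. It adds 1,2 and through its α-carbon to 10 and gives racemic (6E,10E,14E)-17-chloro-2,6,10,14-tetramethylheptadeca-2,6,10,14-tetraen-5-ol F4. Dess–Martin periodinane oxidises this to (6E,10E,14E)-17-chloro-2,6,10,14-tetramethylheptadeca-2,6,10,14-tetraen-5-one F5. Corey–Bakshi–Shibata reduction with (S)-2-methyl-CBS-oxazaborolidine and catecholborane in toluene at −78 °C, with the α-methylalkenyl group as the large substituent, gives the (R)-alcohol 16.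

Step 15 (macrocyclisation: oligomers or an (E)/(Z) mixture at C1=C2 are possible). The fallback sets out from 21 and comes back at 28; the ring is closed by an intramolecular Wittig reaction of a stabilised phosphorane, which is normally more (E)-selective for trisubstituted enoates than a phosphonate. NaI in 2-butanone at 80 °C converts 21 into iodide 24, here isolated. Heating 24 with methyl (triphenylphosphoranylidene)acetate (2.2 equiv, EtOAc, reflux; C-alkylation then transylidation) gives methyl (5E,9E,13R,14E)-13-(2-{[tert-butyl(dimethyl)silyl]oxy}ethyl)-6,10,14,18-tetramethyl-2-(triphenylphosphoranylidene)nonadeca-5,9,14,17-tetraenoate F6. Bu4NF in THF gives methyl (5E,9E,13R,14E)-13-(2-hydroxyethyl)-6,10,14,18-tetramethyl-2-(triphenylphosphoranylidene)nonadeca-5,9,14,17-tetraenoate F7. Dess–Martin periodinane in CH2Cl2 at 0 °C gives methyl (5E,9E,13R,14E)-6,10,14,18-tetramethyl-13-(2-oxoethyl)-2-(triphenylphosphoranylidene)nonadeca-5,9,14,17-tetraenoate F8. This aldehyde is not stored but added slowly to toluene at 110 °C (final 1 mM), where it closes to 28.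

**Further compounds**
F1 | step 5 | (6E,10E)-3-bromo-13-chloro-2,6,10-trimethyltrideca-6,10-dien-2-ol (racemic) | CC(C)(O)C(Br)CC/C(C)=C/CC/C(C)=C/CCCl
F2 | step 5 | 3-[(3E,7E)-10-chloro-3,7-dimethyldeca-3,7-dien-1-yl]-2,2-dimethyloxirane (racemic) | CC1(C)OC1CC/C(C)=C/CC/C(C)=C/CCCl
F3 | step 5 | (4E,8E)-11-chloro-4,8-dimethylundeca-4,8-dienal | O=CCC/C(C)=C/CC/C(C)=C/CCCl
F4 | step 8 | (6E,10E,14E)-17-chloro-2,6,10,14-tetramethylheptadeca-2,6,10,14-tetraen-5-ol (racemic) | CC(C)=CCC(O)/C(C)=C/CC/C(C)=C/CC/C(C)=C/CCCl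
F5 | step 8 | (6E,10E,14E)-17-chloro-2,6,10,14-tetramethylheptadeca-2,6,10,14-tetraen-5-one | CC(C)=CCC(=O)/C(C)=C/CC/C(C)=C/CC/C(C)=C/CCCl
F6 | step 15 | methyl (5E,9E,13R,14E)-13-(2-{[tert-butyl(dimethyl)silyl]oxy}ethyl)-6,10,14,18-tetramethyl-2-(triphenylphosphoranylidene)nonadeca-5,9,14,17-tetraenoate | CC(C)(C)[Si](C)(C)OCC[C@H](/C(C)=C/CC=C(C)C)CC/C(C)=C/CC/C(C)=C/CCC(C(=O)OC)=P(c1ccccc1)(c1ccccc1)c1ccccc1
F7 | step 15 | methyl (5E,9E,13R,14E)-13-(2-hydroxyethyl)-6,10,14,18-tetramethyl-2-(triphenylphosphoranylidene)nonadeca-5,9,14,17-tetraenoate | OCC[C@H](/C(C)=C/CC=C(C)C)CC/C(C)=C/CC/C(C)=C/CCC(C(=O)OC)=P(c1ccccc1)(c1ccccc1)c1ccccc1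
F8 | step 15 | methyl (5E,9E,13R,14E)-6,10,14,18-tetramethyl-13-(2-oxoethyl)-2-(triphenylphosphoranylidene)nonadeca-5,9,14,17-tetraenoate | O=CC[C@H](/C(C)=C/CC=C(C)C)CC/C(C)=C/CC/C(C)=C/CCC(C(=O)OC)=P(c1ccccc1)(c1ccccc1)c1ccccc1
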